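If a catalyst stops a reaction before the clock does, then the thing to reckon is a ration and not a time, so I began from what was charged and read.

all flasks: J 14 mM; temperature 35 °C

| charge | Q | X | remark | time |
|---|---|---|---|---|
| east | 0.13 M | 0.26 M | the very flask that is asked about, followed so far |  |
| south-east | 0.20 M | 0.26 M | run made earlier |  |
| flask | 0.13 M | 0.260 M |  | 1.5 h |

| east: time / min | east: G / % | south-east: time / min | south-east: G / % |
|---|---|---|---|
| 6.00 | 19.3 | 5.00 | 14.4 |
| 12.0 | 34.1 | 12.0 | 34.1 |
| 30.0 | 50.9 | 25.0 | 42.7 |
| 80.0 | 52.7 | 60.0 | 46.8 |

(readings scatter by 1 percentage point)

- birch: at 1.5 h add X, 50.0% of the amount charged, then wait 50 min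
- elm: at 1.5 h take out 90% of the G then present, then wait 50 min
- alder: at 1.5 h raise the temperature by 15 K, then wait 50 min
- ash: at 1.5 h add J, 100% of the amount charged, then wait 50 min
- cedar: change nothing and wait 50 min more

- removed G is counted in
- additions bring no volume worth counting
- the earlier runs do not show what temperature does; that part of a forecast is a guess

* G, in percent of the Q first charged, at 1.5 h
* what to do for the largest gain in G; "none" if nothing gains more than 2 percentage points (birch / elm / alder / ash / cedar / none)
* G present, with what was taken out counted in, in percent of the Q first charged, after birch
* G present, with what was taken out counted in, in percent of the Q first charged, after alder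

At 12.0 min the east and south-east runs both stood at 34.1% of their Q, so their early course reads as first order in Q, with k = 0.0348 min⁻¹. My first extreme was a J that never dies: the east flask, which is the flask asked about, would then reach 95.6% by 1.5 h, yet its last reading was 52.7%. My second extreme was a J that dies by the clock whatever else is present: both runs would then stop at one percentage, yet east stood at 52.7% and south-east at 46.8%, a gap of 5.9 percentage points against a scatter of 1 point. So I placed the real flask between them, with J dying faster the more G stands beside it.

I let the working share of J fall at a rate proportional to c(G), and let G form in proportion to that share and to the unused Q, with y the G as a fraction of the Q charged. Dividing one rate by the other removes time, and from start to stop it leaves c(Q)/c(J), both as charged, times [ln(1/(1−y)) − y]. The east run reads 2.06 and the south-east run 2.33, and I took their mean, 2.19, as the catalyst ration, the deactivation allowance per J charged, with X and temperature held.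

I committed to G near the last east reading, since that flask rose 1.8 points between 30.0 min and 80.0 min. Birch, elm, alder and cedar add no J, so I expected each to stay inside 2 points, alder by a guess, while ash adds 100% of the J charged and so brings fresh allowance.

The forecast gave 53%, ash as best, 53.8% after birch and 54% after alder, on the ground that “Fresh J should restart conversion”. The flask gave 53.0%, ash with a gain of 5.2 points, 53.1% after birch and 53.0% after alder.

    Q + J ⇌ J + L (K = 1.40, k = 6.60 M⁻¹ min⁻¹, Ea = 65.0 kJ mol⁻¹, ΔH = −32.0 kJ mol⁻¹)
    X + J + L → J + G (k = 73.0 M⁻² min⁻¹, Ea = 50.0 kJ mol⁻¹)
    J + G → D (k = 1.30 M⁻¹ min⁻¹, Ea = 65.0 kJ mol⁻¹)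
    (constants at 35 °C)

Taken out of the run, the loss of J + G to D lifts G at 1.5 h from 53.0% to 99.1%, the main reason for the stop. The result in this flask reads a ration of 2.09, against my 2.19 from the earlier runs. The neighbour flask with 0.33 M of Q and the same J reached 36.2%, less than this flask, and that neighbour's G reads a ration of 2.06, less than my 2.19.

The numbers in the tables are simulated from invented constants; the scatter is artificial.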